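**Retrosynthetic overview**
- Kanzonol I is traced back through its TIPS ether to a 2-alkoxy-3-arylchroman whose C2 alkoxy group is a removable chiral auxiliary.
- The strategy rests on ring C (O1–C2–C3–C4–C4a–C8a). O1, C8a, C4a and C4 come from an o-quinone methide of the symmetric 3,5-dimethoxy-4-prenylphenol. C2–C3 comes from an (E)-enol ether whose β-carbon, C3, is the only stereocentre and carries chromene ring B.
- C4–C3 and O1–C2 are disconnected together by an auxiliary-controlled inverse-demand hetero-Diels–Alder reaction. The enol ether comes from the ring B aldehyde by Takai iodo-olefination and CuI-catalysed C–O coupling with (1R,2S)-trans-2-phenylcyclohexanol.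
- The methide precursor comes from 1,3-dimethoxybenzene by lithiation/prenylation, C–H borylation/oxidation, ortho-formylation, O-Boc carbonate formation and aldehyde reduction.
- Ring order: both benzene rings are bought, the 2,2-dimethylpyran of ring B is closed first (propargyl ether Claisen cascade), and ring C is closed afterwards by the cycloaddition.

Key step: step 12

Assumption: the enol ether of the (1R,2S)-auxiliary is taken to react through its s-trans conformer on the face remote from the phenyl group, which a model places with (3R). If the facial sense proves opposite, the antipodal (1S,2R)-alcohol is used in the same sequence.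

**Route**

Step 1
Reactants: 1 1,3-dimethoxybenzene; 2 prenyl bromide (1-bromo-3-methylbut-2-ene)
Product: 4 1,3-dimethoxy-2-(3-methylbut-2-en-1-yl)benzene, via 2,6-dimethoxyphenyllithium 3 (not isolated)
Conditions: n-BuLi, THF, 0 °C to rt; then 2, −78 °C to rt
Reagents that add atoms: none
Why: Directed ortho-lithiation at the carbon flanked by both methoxy groups, followed by SN2 alkylation of the aryllithium with the primary allylic bromide, should give the 2-prenyl arene as the only regioisomer.

Step 2
Reactants: 4 1,3-dimethoxy-2-(3-methylbut-2-en-1-yl)benzene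
Product: 5 2-[3,5-dimethoxy-4-(3-methylbut-2-en-1-yl)phenyl]-4,4,5,5-tetramethyl-1,3,2-dioxaborolane
Conditions: [Ir(OMe)(cod)]2 (1.5 mol%), 4,4'-di-tert-butyl-2,2'-bipyridine (3 mol%), B2pin2 (1.0 equiv), THF, 60 °C
Reagents that add atoms: bis(pinacolato)diboron, CC1(C)OB(OC1(C)C)B1OC(C)(C)C(C)(C)O1
Why: Iridium-catalysed aromatic C–H borylation is sterically governed and should take the only ring C–H without an ortho substituent, the one meta to both methoxy groups, while the trisubstituted prenyl alkene is left alone.

Step 3
Reactants: 5 2-[3,5-dimethoxy-4-(3-methylbut-2-en-1-yl)phenyl]-4,4,5,5-tetramethyl-1,3,2-dioxaborolane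
Product: 6 3,5-dimethoxy-4-(3-methylbut-2-en-1-yl)phenol
Conditions: NaBO3·4H2O, THF/H2O, rt
Reagents that add atoms: sodium perborate tetrahydrate (peroxoborate dimer), [Na+].[Na+].O[B-]1(O)OO[B-](O)(O)OO1
Why: Oxidation of the aryl boronate (peroxoborate attack at boron, 1,2-aryl shift to oxygen, hydrolysis) should give the phenol under mild conditions that spare the prenyl alkene.

Step 4
Reactants: 6 3,5-dimethoxy-4-(3-methylbut-2-en-1-yl)phenol
Product: 7 2-hydroxy-4,6-dimethoxy-5-(3-methylbut-2-en-1-yl)benzaldehyde
Conditions: MgCl2, Et3N, (CH2O)n, MeCN, reflux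
Reagents that add atoms: paraformaldehyde (as formaldehyde), C=O
Why: Magnesium-mediated ortho-formylation (Casnati–Skattebøl reaction) delivers formaldehyde to the carbon ortho to the magnesium phenoxide, and because the two ortho positions of the symmetric phenol are equivalent only one aldehyde can form.

Step 5
Reactants: 7 2-hydroxy-4,6-dimethoxy-5-(3-methylbut-2-en-1-yl)benzaldehyde
Product: 8 tert-butyl 2-formyl-3,5-dimethoxy-4-(3-methylbut-2-en-1-yl)phenyl carbonate
Conditions: Boc2O, iPr2NEt, DMAP (cat.), CH2Cl2, 0 °C to rt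
Reagents that add atoms: di-tert-butyl dicarbonate, CC(C)(C)OC(=O)OC(=O)OC(C)(C)C
Why: DMAP-catalysed O-acylation with Boc2O should convert the hydrogen-bonded phenol into its tert-butyl carbonate, the group that later triggers methide formation.

Step 6
Reactants: 8 tert-butyl 2-formyl-3,5-dimethoxy-4-(3-methylbut-2-en-1-yl)phenyl carbonate
Product: 9 tert-butyl 2-(hydroxymethyl)-3,5-dimethoxy-4-(3-methylbut-2-en-1-yl)phenyl carbonate
Conditions: BH3·NH2tBu, CH2Cl2, 0 °C; pH 7 buffer work-up
Reagents that add atoms: none
Why: Amine–borane carbonyl reduction hands hydride to the aldehyde and holds the oxygen as a covalent borate until neutral work-up, so no free alkoxide arises to shift the Boc group and release the methide early, and the amine-bound borane does not hydroborate the prenyl alkene as free BH3 would.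

Step 7
Reactants: 10 2,4-dihydroxybenzaldehyde
Product: 11 2-hydroxy-4-(triisopropylsilyloxy)benzaldehyde
Conditions: TIPSCl, imidazole, CH2Cl2, 0 °C
Reagents that add atoms: triisopropylsilyl chloride, CC(C)[Si](Cl)(C(C)C)C(C)C
Why: Phenol silylation should occur only at the 4-hydroxyl, because the 2-hydroxyl is locked in a hydrogen bond to the aldehyde and is far less nucleophilic.

Step 8
Reactants: 11 2-hydroxy-4-(triisopropylsilyloxy)benzaldehyde; 12 2-methylbut-3-yn-2-ol
Product: 14 2-[(2-methylbut-3-yn-2-yl)oxy]-4-(triisopropylsilyloxy)benzaldehyde, via propargylic trifluoroacetate 13 (not isolated)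
Conditions: 12, (CF3CO)2O, DBU, MeCN, −5 °C; then 11, DBU, CuCl2·2H2O (1 mol%), MeCN, −5 to 0 °C
Reagents that add atoms: none
Why: Copper-catalysed propargylic substitution (phenoxide capture of the copper-bound propargyl/allenylidene species formed from the tertiary trifluoroacetate) should place the 1,1-dimethylpropargyl group on the remaining hydroxyl, which direct SN2 chemistry cannot do at a tertiary centre.

Step 9
Reactants: 14 2-[(2-methylbut-3-yn-2-yl)oxy]-4-(triisopropylsilyloxy)benzaldehyde
Product: 16 2,2-dimethyl-5-(triisopropylsilyloxy)-2H-chromene-8-carbaldehyde, via allenyl phenol 15 (not isolated)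
Conditions: o-xylene, 140 °C
Reagents that add atoms: none
Why: The aryl propargyl ether Claisen rearrangement ([3,3] shift to the only free ortho carbon, enolisation to allenyl phenol 15, 1,5-hydrogen shift and oxa-6π electrocyclisation) should close the 2,2-dimethyl-2H-pyran ring, with the regiochemistry fixed because the aldehyde blocks the other ortho position.

Step 10
Reactants: 16 2,2-dimethyl-5-(triisopropylsilyloxy)-2H-chromene-8-carbaldehyde
Product: 17 8-[(E)-2-iodovinyl]-2,2-dimethyl-5-(triisopropylsilyloxy)-2H-chromene
Conditions: CrCl2, CHI3, THF, 0 °C to rt, dark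
Reagents that add atoms: iodoform, IC(I)I
Why: Takai iodo-olefination (addition of the geminal dichromium reagent from CHI3 and CrCl2 to the aldehyde, then elimination) should give the one-carbon-extended vinyl iodide with the E geometry typical of aromatic aldehydes, without touching the chromene alkene or the silyl ether.

Step 11
Reactants: 17 8-[(E)-2-iodovinyl]-2,2-dimethyl-5-(triisopropylsilyloxy)-2H-chromene; 18 (1R,2S)-trans-2-phenylcyclohexanol
Product: 19 2,2-dimethyl-8-{(E)-2-[(1R,2S)-2-phenylcyclohexyloxy]vinyl}-5-(triisopropylsilyloxy)-2H-chromene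
Conditions: CuI (10 mol%), 3,4,7,8-tetramethyl-1,10-phenanthroline (20 mol%), Cs2CO3, toluene, 80 °C
Reagents that add atoms: none
Why: Copper-catalysed Ullmann-type C–O coupling of a vinyl iodide with an aliphatic alcohol proceeds with retention of alkene geometry, so the E-iodide should give the E-enol ether of the auxiliary without disturbing its two stereocentres.

Step 12
Reactants: 9 tert-butyl 2-(hydroxymethyl)-3,5-dimethoxy-4-(3-methylbut-2-en-1-yl)phenyl carbonate; 19 2,2-dimethyl-8-{(E)-2-[(1R,2S)-2-phenylcyclohexyloxy]vinyl}-5-(triisopropylsilyloxy)-2H-chromene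
Product: 21 (2S,3R)-3-[2,2-dimethyl-5-(triisopropylsilyloxy)-2H-chromen-8-yl]-5,7-dimethoxy-6-(3-methylbut-2-en-1-yl)-2-[(1R,2S)-2-phenylcyclohexyloxy]chroman (2,3-trans), via o-quinone methide 20 (not isolated)
Conditions: 19 (1 equiv), 9 (1.5 equiv), t-BuMgCl (1.5 equiv), toluene, −78 °C to rt
Reagents that add atoms: none
Why: Proposed new method: t-BuMgCl deprotonates the benzylic alcohol of 9, the Boc group shifts from the phenolic to the benzylic oxygen, and the magnesium phenoxide expels tert-butyl carbonate to release o-quinone methide 20 below room temperature, which enol ether 19 traps in an asynchronous inverse-electron-demand hetero-Diels–Alder reaction in which the electron-rich, aryl-bearing β-carbon bonds to the exocyclic methylene (C3–C4) and the methide oxygen bonds to the alkoxy carbon (O1–C2). The closest known reaction types are the diastereoselective [4+2] cycloaddition of o-quinone methides, made in this way from O-Boc salicyl alcohols, with vinyl ethers of trans-2-phenylcyclohexanol, and the racemic cycloaddition of o-quinone methides with achiral β-aryl enol ethers to 2-alkoxyisoflavans; new here is their combination, an auxiliary-bearing β-aryl enol ether against an unsubstituted, donor-rich methide. Ring C is closed by this intermolecular [4+2] cycloaddition, four atoms (O1, C8a, C4a, C4) coming from 20 and two (C2, C3) from 19. C3 is controlled by the phenyl group of the auxiliary, which covers one face of the s-trans enol ether so that the methide adds to the open face, and the temporary centre C2 follows from suprafacial addition to the E-alkene (2,3-trans). The step needs facial selectivity and a single regiochemistry: the first rests on the auxiliary, the second on the polarity match between the oxygen-bearing alkene carbon and the methide oxygen, and since C4 is a methylene group the endo or exo orientation has no stereochemical consequence. The two methoxy groups stabilise the methide so that it should be selective and slow to oligomerise, and the basic, non-oxidising and non-reducing conditions leave the prenyl and chromene alkenes and the TIPS ether intact.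

Step 13
Reactants: 21 (2S,3R)-3-[2,2-dimethyl-5-(triisopropylsilyloxy)-2H-chromen-8-yl]-5,7-dimethoxy-6-(3-methylbut-2-en-1-yl)-2-[(1R,2S)-2-phenylcyclohexyloxy]chroman
Product: 22 (3R)-3-[2,2-dimethyl-5-(triisopropylsilyloxy)-2H-chromen-8-yl]-5,7-dimethoxy-6-(3-methylbut-2-en-1-yl)chroman
Conditions: Et3SiH, BF3·OEt2, CH2Cl2, −78 to −40 °C
Reagents that add atoms: none
Why: Lewis-acid ionisation of the aryl alkyl acetal to the C2 oxocarbenium ion and hydride capture from Et3SiH (ionic reductive deoxygenation) should remove the temporary C2 centre at low temperature before H3 can be lost, so C3 stays untouched and auxiliary alcohol 18 is recovered.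

Step 14
Reactants: 22 (3R)-3-[2,2-dimethyl-5-(triisopropylsilyloxy)-2H-chromen-8-yl]-5,7-dimethoxy-6-(3-methylbut-2-en-1-yl)chroman
Product: 23 Kanzonol I
Conditions: TBAF, AcOH, THF, 0 °C
Reagents that add atoms: none
Why: Fluoride-mediated desilylation, buffered with AcOH so that no free phenoxide or strong base is present, should release the phenol without affecting the chromene, prenyl or methyl ether groups.

**Compound list**
1 | 1,3-dimethoxybenzene | COc1cccc(OC)c1 | starting material
2 | prenyl bromide (1-bromo-3-methylbut-2-ene) | CC(C)=CCBr | starting material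
3 | 2,6-dimethoxyphenyllithium | [Li]c1c(OC)cccc1OC | intermediate
4 | 1,3-dimethoxy-2-(3-methylbut-2-en-1-yl)benzene | COc1cccc(OC)c1CC=C(C)C | intermediate
5 | 2-[3,5-dimethoxy-4-(3-methylbut-2-en-1-yl)phenyl]-4,4,5,5-tetramethyl-1,3,2-dioxaborolane | COc1cc(B2OC(C)(C)C(C)(C)O2)cc(OC)c1CC=C(C)C | intermediate
6 | 3,5-dimethoxy-4-(3-methylbut-2-en-1-yl)phenol | COc1cc(O)cc(OC)c1CC=C(C)C | intermediate
7 | 2-hydroxy-4,6-dimethoxy-5-(3-methylbut-2-en-1-yl)benzaldehyde | COc1cc(O)c(C=O)c(OC)c1CC=C(C)C | intermediate
8 | tert-butyl 2-formyl-3,5-dimethoxy-4-(3-methylbut-2-en-1-yl)phenyl carbonate | COc1cc(OC(=O)OC(C)(C)C)c(C=O)c(OC)c1CC=C(C)C | intermediate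
9 | tert-butyl 2-(hydroxymethyl)-3,5-dimethoxy-4-(3-methylbut-2-en-1-yl)phenyl carbonate | COc1cc(OC(=O)OC(C)(C)C)c(CO)c(OC)c1CC=C(C)C | intermediate
10 | 2,4-dihydroxybenzaldehyde | O=Cc1ccc(O)cc1O | starting material
11 | 2-hydroxy-4-(triisopropylsilyloxy)benzaldehyde | O=Cc1ccc(O[Si](C(C)C)(C(C)C)C(C)C)cc1O | intermediate
12 | 2-methylbut-3-yn-2-ol | CC(C)(O)C#C | starting material
13 | 2-methylbut-3-yn-2-yl trifluoroacetate | CC(C)(OC(=O)C(F)(F)F)C#C | intermediate
14 | 2-[(2-methylbut-3-yn-2-yl)oxy]-4-(triisopropylsilyloxy)benzaldehyde | O=Cc1ccc(O[Si](C(C)C)(C(C)C)C(C)C)cc1OC(C)(C)C#C | intermediate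
15 | 2-hydroxy-3-(3-methylbuta-1,2-dien-1-yl)-4-(triisopropylsilyloxy)benzaldehyde | O=Cc1ccc(O[Si](C(C)C)(C(C)C)C(C)C)c(C=C=C(C)C)c1O | intermediate
16 | 2,2-dimethyl-5-(triisopropylsilyloxy)-2H-chromene-8-carbaldehyde | O=Cc1ccc(O[Si](C(C)C)(C(C)C)C(C)C)c2c1OC(C)(C)C=C2 | intermediate
17 | 8-[(E)-2-iodovinyl]-2,2-dimethyl-5-(triisopropylsilyloxy)-2H-chromene | I/C=C/c1ccc(O[Si](C(C)C)(C(C)C)C(C)C)c2c1OC(C)(C)C=C2 | intermediate
18 | (1R,2S)-trans-2-phenylcyclohexanol | O[C@@H]1CCCC[C@H]1c1ccccc1 | starting material
19 | 2,2-dimethyl-8-{(E)-2-[(1R,2S)-2-phenylcyclohexyloxy]vinyl}-5-(triisopropylsilyloxy)-2H-chromene | O(/C=C/c1ccc(O[Si](C(C)C)(C(C)C)C(C)C)c2c1OC(C)(C)C=C2)[C@@H]1CCCC[C@H]1c1ccccc1 | intermediate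
20 | 3,5-dimethoxy-6-methylidene-4-(3-methylbut-2-en-1-yl)cyclohexa-2,4-dien-1-one (o-quinone methide) | C=C1C(=O)C=C(OC)C(CC=C(C)C)=C1OC | intermediate
21 | (2S,3R)-3-[2,2-dimethyl-5-(triisopropylsilyloxy)-2H-chromen-8-yl]-5,7-dimethoxy-6-(3-methylbut-2-en-1-yl)-2-[(1R,2S)-2-phenylcyclohexyloxy]chroman (2,3-trans) | COc1cc2c(c(OC)c1CC=C(C)C)C[C@H](c1ccc(O[Si](C(C)C)(C(C)C)C(C)C)c3c1OC(C)(C)C=C3)[C@@H](O[C@@H]1CCCC[C@H]1c1ccccc1)O2 | intermediate
22 | (3R)-3-[2,2-dimethyl-5-(triisopropylsilyloxy)-2H-chromen-8-yl]-5,7-dimethoxy-6-(3-methylbut-2-en-1-yl)chroman | COc1cc2c(c(OC)c1CC=C(C)C)C[C@H](c1ccc(O[Si](C(C)C)(C(C)C)C(C)C)c3c1OC(C)(C)C=C3)CO2 | intermediate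
23 | Kanzonol I, 8-[(3R)-5,7-dimethoxy-6-(3-methylbut-2-en-1-yl)chroman-3-yl]-2,2-dimethyl-2H-chromen-5-ol | COc1cc2c(c(OC)c1CC=C(C)C)C[C@H](c1ccc(O)c3c1OC(C)(C)C=C3)CO2 | target

**Step count**
Total: 14 steps. Longest linear sequence: 9 steps (steps 1–6, then 12–14, from 1,3-dimethoxybenzene).

**Steps most likely to fail**

1. Step 12 (proposed new method). The auxiliary may discriminate poorly between the faces of the β-aryl enol ether, or the hindered dienophile may capture the methide so slowly that methide oligomerisation wins. The fallback gives up auxiliary control in favour of a racemic cycloaddition with a small enol ether and a resolution; it sets out from aldehyde 16 and carbonate 9 and rejoins the route at 22. Wittig methoxymethylenation of 16 (Ph3P=CHOMe from (methoxymethyl)triphenylphosphonium chloride and KOtBu, THF, 0 °C) should give the achiral methyl enol ether F1 as an E/Z mixture, which is used as such and in excess. The same t-BuMgCl-triggered methide generation from 9 in its presence should give the racemic 2-methoxy-3-arylchroman F2 as a cis/trans mixture, both isomers converging in the next operation. Reduction with Et3SiH and BF3·OEt2 should then give the racemic silyl ether F3. Preparative HPLC on a chiral stationary phase separates the enantiomers of F3, the (R)-enantiomer being 22.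

2. Step 11. C–O bond formation at the hindered secondary alcohol may be sluggish, so that base-induced dehydroiodination of the styryl iodide to the arylacetylene or erosion of the alkene geometry takes over. The fallback builds the enol ether by olefination instead of C–O coupling; it sets out from auxiliary alcohol 18 and aldehyde 16 and rejoins the route at 19. Treatment of 18 with paraformaldehyde and HCl gas in CH2Cl2 should give the chloromethyl ether F4. Arbuzov reaction of F4 with ethyl diphenylphosphinite (Ph2POEt, 100 °C) should give the alkoxymethyl diphenylphosphine oxide F5. Lithiation of F5 (LDA, THF, −78 °C) and addition to 16 should give the β-hydroxy phosphine oxide adducts F6, which are stable and separable by chromatography. The anti-configured adducts undergo stereospecific syn elimination of diphenylphosphinate with NaH in DMF (Horner–Wittig reaction) to give the E-enol ether 19.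

3. Step 13. The oxocarbenium ion may lose the C3 proton, which would erase the stereocentre through a 4H-chromene that is then reduced without control, or the Lewis acid may attack the chromene or prenyl alkene. The fallback replaces silane capture of the cation by hydrolysis, borohydride reduction and ring closure; it sets out from 21 and rejoins the route at 22. Mild aqueous acid (PPTS, THF/H2O, rt) should hydrolyse the acetal to the lactol F7 and return the auxiliary. Immediate reduction of F7, kept cold, with NaBH4 in MeOH/THF at 0 °C should give the phenol–primary alcohol F8 through the ring-opened hydroxy aldehyde. Mitsunobu etherification of F8 (PPh3, DIAD, THF, 0 °C) closes ring C at the primary carbon without touching C3 and gives 22.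

**Further compounds**
F1 | step 12 | 8-(2-methoxyvinyl)-2,2-dimethyl-5-(triisopropylsilyloxy)-2H-chromene (E/Z mixture) | COC=Cc1ccc(O[Si](C(C)C)(C(C)C)C(C)C)c2c1OC(C)(C)C=C2
F2 | step 12 | racemic 3-[2,2-dimethyl-5-(triisopropylsilyloxy)-2H-chromen-8-yl]-2,5,7-trimethoxy-6-(3-methylbut-2-en-1-yl)chroman (cis/trans mixture) | COc1cc2c(c(OC)c1CC=C(C)C)CC(c1ccc(O[Si](C(C)C)(C(C)C)C(C)C)c3c1OC(C)(C)C=C3)C(OC)O2
F3 | step 12 | racemic 3-[2,2-dimethyl-5-(triisopropylsilyloxy)-2H-chromen-8-yl]-5,7-dimethoxy-6-(3-methylbut-2-en-1-yl)chroman | COc1cc2c(c(OC)c1CC=C(C)C)CC(c1ccc(O[Si](C(C)C)(C(C)C)C(C)C)c3c1OC(C)(C)C=C3)CO2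
F4 | step 11 | chloromethyl (1R,2S)-2-phenylcyclohexyl ether | ClCO[C@@H]1CCCC[C@H]1c1ccccc1
F5 | step 11 | {[(1R,2S)-2-phenylcyclohexyloxy]methyl}diphenylphosphine oxide | O=P(CO[C@@H]1CCCC[C@H]1c1ccccc1)(c1ccccc1)c1ccccc1
F6 | step 11 | 1-[2,2-dimethyl-5-(triisopropylsilyloxy)-2H-chromen-8-yl]-2-(diphenylphosphoryl)-2-[(1R,2S)-2-phenylcyclohexyloxy]ethanol (diastereomers) | OC(c1ccc(O[Si](C(C)C)(C(C)C)C(C)C)c2c1OC(C)(C)C=C2)C(O[C@@H]1CCCC[C@H]1c1ccccc1)P(=O)(c1ccccc1)c1ccccc1
F7 | step 13 | (3R)-3-[2,2-dimethyl-5-(triisopropylsilyloxy)-2H-chromen-8-yl]-5,7-dimethoxy-6-(3-methylbut-2-en-1-yl)chroman-2-ol (anomer mixture) | COc1cc2c(c(OC)c1CC=C(C)C)C[C@H](c1ccc(O[Si](C(C)C)(C(C)C)C(C)C)c3c1OC(C)(C)C=C3)C(O)O2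
F8 | step 13 | 2-{(2R)-2-[2,2-dimethyl-5-(triisopropylsilyloxy)-2H-chromen-8-yl]-3-hydroxypropyl}-3,5-dimethoxy-4-(3-methylbut-2-en-1-yl)phenol | COc1cc(O)c(C[C@H](c2ccc(O[Si](C(C)C)(C(C)C)C(C)C)c3c2OC(C)(C)C=C3)CO)c(OC)c1CC=C(C)C
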